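**Strategy.** Both ester bonds are cut first, to malonic acid and two molecules of labda-7,13E-dien-15-ol. The bicycle is then taken apart at C9–C10 and at C4–C5: ring A (C1–C5, C10) is not closed directly but grows out of a 1,2,2-trimethylcyclopentane. Ionisation of a C5 carbinyl triflate attached to this ring lets quaternary C4 shift from C10 to C5; the new tertiary C10 cation is trapped at C9 by a C7-silylated E-alkene, which closes ring B and leaves the C7=C8 bond. One operation thus sets C5, C9 and C10. The step exploits the C5 methine flanked by the fully substituted C4 and C10. Its precursor is an acyclic geraniol-derived chain bearing a cyclopentyl carbinol.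

Key step: step 6

Remark: C1–C20 are labdane locants and are used for the acyclic precursors as well (C5 carbinol carbon, C7 silyl-bearing carbon, C10 ring quaternary carbon).
Remark: ketone 3 is made as a racemate; its quaternary carbon becomes the planar C10 cation in step 6, so 10 is a racemate and 11–13 are mixtures of two epimers at that carbon, drawn without a descriptor there.
Remark: 1, 4, 16, the silylboronate of step 4 and 2,2-dimethylcyclopentanone (used in one fallback) are taken as commercial.

Step 1
Reactants: 1 1-(2-methylcyclopent-1-en-1-yl)ethan-1-one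
Product: 3 1-(1,2,2-trimethylcyclopentyl)ethan-1-one (racemic), via lithium enolate 2 (not isolated)
Conditions: Me2CuLi, Et2O, 0 °C; then MeI, HMPA, THF, 0 → 25 °C
Reagents that add atoms: lithium dimethylcuprate, [Li+].C[Cu-]C; iodomethane, CI
Why: Tandem conjugate addition–enolate alkylation: the cuprate should add to the β-carbon of the tetrasubstituted enone as it does with other β,β-disubstituted acyl alkenes, and the regiodefined enolate 2 should be C-methylated by the small electrophile in the presence of HMPA before it equilibrates, which gives the quaternary carbon as a racemate.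

Step 2
Reactants: 4 geranyl acetate
Product: 6 (2E,6E)-3,7-dimethyl-8-oxoocta-2,6-dien-1-yl acetate, via allylic alcohol 5 (not isolated)
Conditions: SeO2 (cat.), t-BuOOH, salicylic acid (cat.), CH2Cl2, 25 °C; crude product, then MnO2, CH2Cl2, 25 °C
Reagents that add atoms: selenium dioxide, O=[Se]=O; tert-butyl hydroperoxide, CC(C)(C)OO
Why: Riley allylic oxidation (ene reaction, then [2,3]-sigmatropic shift) should attack the E-methyl group of the electron-rich terminal alkene and not the acetate-deactivated one, and MnO2 should take allylic alcohol 5 on to the E-enal without touching the alkene geometry.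

Step 3
Reactants: 3 1-(1,2,2-trimethylcyclopentyl)ethan-1-one; 6 (2E,6E)-3,7-dimethyl-8-oxoocta-2,6-dien-1-yl acetate
Product: 10 (2E,6E,8E)-3,7-dimethyl-10-oxo-10-(1,2,2-trimethylcyclopentyl)deca-2,6,8-trien-1-yl acetate, via lithium enolate 7 (not isolated), via lithium aldolate 8 (not isolated), via mesylate 9 (not isolated)
Conditions: LDA, THF, −78 °C; 6, −78 °C; MsCl, −78 → 0 °C; DBU, 0 → 25 °C
Reagents that add atoms: none
Why: Directed aldol condensation: 3 can enolise only at its methyl group, enolate 7 should add 1,2 to the aldehyde far faster than it attacks the acetate at −78 °C, and E1cB elimination of mesylate 9 should give the conjugated E-dienone.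

Step 4
Reactants: 10 (2E,6E,8E)-3,7-dimethyl-10-oxo-10-(1,2,2-trimethylcyclopentyl)deca-2,6,8-trien-1-yl acetate
Product: 11 (2E,6E,8R)-8-[dimethyl(phenyl)silyl]-3,7-dimethyl-10-oxo-10-(1,2,2-trimethylcyclopentyl)deca-2,6-dien-1-yl acetate
Conditions: PhMe2Si–B(pin), CuCl (cat.), chiral imidazolinium salt (NHC precursor, cat.), NaOt-Bu (cat.), THF, −78 °C; then MeOH, aq. NH4Cl
Reagents that add atoms: (dimethylphenylsilyl)boronic acid pinacol ester, CC1(C)OB(OC1(C)C)[Si](C)(C)c1ccccc1
Why: NHC–copper-catalysed conjugate silyl transfer from a silylboronate, which on acyclic dienones should add 1,4 and leave the γ,δ-alkene as an E-allylsilane; the chiral ligand, used as the antipode that delivers silicon to the enone face leading to the R centre, should set the C–Si stereocentre under catalyst control.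

Step 5
Reactants: 11 (2E,6E,8R)-8-[dimethyl(phenyl)silyl]-3,7-dimethyl-10-oxo-10-(1,2,2-trimethylcyclopentyl)deca-2,6-dien-1-yl acetate
Product: 12 (2E,6E,8R,10S)-8-[dimethyl(phenyl)silyl]-10-hydroxy-3,7-dimethyl-10-(1,2,2-trimethylcyclopentyl)deca-2,6-dien-1-yl acetate
Conditions: (R)-Me-CBS oxazaborolidine, catecholborane, toluene, −40 °C; then MeOH, aq. NaOH
Reagents that add atoms: none
Why: Corey–Bakshi–Shibata reduction: with the tert-alkyl group as the large and the CH2 chain as the small substituent, the (R)-oxazaborolidine should deliver hydride to the face that gives the (S)-carbinol, and catecholborane should leave the trisubstituted alkenes and the acetate alone.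

Step 6
Reactants: 12 (2E,6E,8R,10S)-8-[dimethyl(phenyl)silyl]-10-hydroxy-3,7-dimethyl-10-(1,2,2-trimethylcyclopentyl)deca-2,6-dien-1-yl acetate
Product: 14 (5S,9S,10S)-labda-7,13E-dien-15-yl acetate, via triflate 13 (not isolated)
Conditions: Tf2O, 2,6-di-tert-butyl-4-methylpyridine, CH2Cl2, −78 → −20 °C
Reagents that add atoms: none
Why: Triflation of the hindered carbinol should be followed on warming by ionisation of 13 that is concerted with a 1,2-shift of C4 from C10 to C5 (Wagner–Meerwein, cyclopentylcarbinyl to cyclohexyl, secondary to tertiary cation), which enlarges the five-membered ring to ring A (C1–C5, C10); the tertiary C10 cation is then attacked by C9 of the allylsilane, and the β-silyl cation at C8 loses silicon to give the C7=C8 bond. The closest known reaction types are the solvolytic ring expansion of (1-alkylcyclopentyl)carbinyl sulfonates, the same cyclopentylcarbinyl-to-cyclohexyl expansion followed by alkene capture in lanosterol and hopene biosynthesis, and the allylsilane-terminated closure of cyclogeranyl-type C10 cations to trans-decalins. Ring A arises by ring expansion, not by closure, and ring B closes in a 6-endo-trig cation–olefin mode through a chair. C5 is set by the (S)-carbinol of 12, because C4 enters anti to the leaving triflate (inversion); C10 is set by the chair, in which C5–C6 and the forming C9–C10 bond are equatorial on ring A (trans fusion, methyl anti to H5); C9 is set by the E geometry of the C8=C9 alkene (side chain equatorial), and the (R)-C7–Si bond is axial and anti to the forming bond (anti SE2′). The step needs C4 to migrate in preference to C1 or the methyl group, which the substrate secures because C4 is the most substituted migrating terminus and C4–C10, joining two fully substituted carbons, is the weakest and most electron-rich bond; it also needs this shift to outrun E2 loss of triflic acid, γ-silyl 1,3-elimination and direct attack of the alkene at C5 (a disfavoured 5-endo mode), which the low temperature and the hindered non-nucleophilic base favour. Both C10 epimers of 13 give the same planar cation, and the acetate-deactivated C13=C14 alkene should not compete for the C8 cation because loss of silicon is faster.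

Step 7
Reactants: 14 (5S,9S,10S)-labda-7,13E-dien-15-yl acetate
Product: 15 (5S,9S,10S)-labda-7,13E-dien-15-ol
Conditions: K2CO3, MeOH, 25 °C
Reagents that add atoms: none
Why: Base-catalysed transesterification (methanolysis) of the primary allylic acetate should free the alcohol without affecting either trisubstituted alkene or any stereocentre.

Step 8
Reactants: 15 (5S,9S,10S)-labda-7,13E-dien-15-ol (2 equiv); 16 malonic acid
Product: 18 bis[(5S,9S,10S)-labda-7,13E-dien-15-yl] malonate (target), via malonate half-ester 17 (not isolated)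
Conditions: DCC, DMAP (cat.), CH2Cl2, 0 → 25 °C
Reagents that add atoms: none
Why: Steglich esterification: carbodiimide activation of each carboxyl group of malonic acid in turn, with DMAP as acyl-transfer catalyst, should acylate the unhindered primary allylic alcohol twice under neutral conditions that leave the alkenes and stereocentres untouched.

**Compound list**

1 | 1-(2-methylcyclopent-1-en-1-yl)ethan-1-one | CC(=O)C1=C(C)CCC1 | starting material
2 | lithium 1-(2,2-dimethylcyclopentylidene)ethan-1-olate | [Li+].CC([O-])=C1CCCC1(C)C | intermediate (not isolated)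
3 | 1-(1,2,2-trimethylcyclopentyl)ethan-1-one, racemic | CC(=O)C1(C)CCCC1(C)C | intermediate
4 | geranyl acetate, (2E)-3,7-dimethylocta-2,6-dien-1-yl acetate | CC(C)=CCC/C(C)=C/COC(C)=O | starting material
5 | (2E,6E)-8-hydroxy-3,7-dimethylocta-2,6-dien-1-yl acetate | OC/C(C)=C/CC/C(C)=C/COC(C)=O | intermediate (not isolated)
6 | (2E,6E)-3,7-dimethyl-8-oxoocta-2,6-dien-1-yl acetate | O=C/C(C)=C/CC/C(C)=C/COC(C)=O | intermediate
7 | lithium 1-(1,2,2-trimethylcyclopentyl)ethen-1-olate | [Li+].C=C([O-])C1(C)CCCC1(C)C | intermediate (not isolated)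
8 | lithium (2E,6E)-1-acetoxy-3,7-dimethyl-10-oxo-10-(1,2,2-trimethylcyclopentyl)deca-2,6-dien-8-olate | [Li+].CC(=O)OC/C=C(C)/CC/C=C(C)/C([O-])CC(=O)C1(C)CCCC1(C)C | intermediate (not isolated)
9 | (2E,6E)-8-[(methanesulfonyl)oxy]-3,7-dimethyl-10-oxo-10-(1,2,2-trimethylcyclopentyl)deca-2,6-dien-1-yl acetate | CC(=O)OC/C=C(C)/CC/C=C(C)/C(OS(C)(=O)=O)CC(=O)C1(C)CCCC1(C)C | intermediate (not isolated)
10 | (2E,6E,8E)-3,7-dimethyl-10-oxo-10-(1,2,2-trimethylcyclopentyl)deca-2,6,8-trien-1-yl acetate, racemic | CC(=O)OC/C=C(C)/CC/C=C(C)/C=C/C(=O)C1(C)CCCC1(C)C | intermediate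
11 | (2E,6E,8R)-8-[dimethyl(phenyl)silyl]-3,7-dimethyl-10-oxo-10-(1,2,2-trimethylcyclopentyl)deca-2,6-dien-1-yl acetate | CC1(C)CCCC1(C)C(=O)C[C@@H]([Si](C)(C)c1ccccc1)/C(C)=C/CC/C(C)=C/COC(C)=O | intermediate
12 | (2E,6E,8R,10S)-8-[dimethyl(phenyl)silyl]-10-hydroxy-3,7-dimethyl-10-(1,2,2-trimethylcyclopentyl)deca-2,6-dien-1-yl acetate | CC1(C)CCCC1(C)[C@@H](O)C[C@@H]([Si](C)(C)c1ccccc1)/C(C)=C/CC/C(C)=C/COC(C)=O | intermediate
13 | (2E,6E,8R,10S)-8-[dimethyl(phenyl)silyl]-3,7-dimethyl-10-(1,2,2-trimethylcyclopentyl)-10-[(trifluoromethanesulfonyl)oxy]deca-2,6-dien-1-yl acetate | CC1(C)CCCC1(C)[C@@H](OS(=O)(=O)C(F)(F)F)C[C@@H]([Si](C)(C)c1ccccc1)/C(C)=C/CC/C(C)=C/COC(C)=O | intermediate (not isolated)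
14 | (5S,9S,10S)-labda-7,13E-dien-15-yl acetate | CC1=CC[C@H]2C(C)(C)CCC[C@]2(C)[C@H]1CC/C(C)=C/COC(C)=O | intermediate
15 | (5S,9S,10S)-labda-7,13E-dien-15-ol | CC1=CC[C@H]2C(C)(C)CCC[C@]2(C)[C@H]1CC/C(C)=C/CO | intermediate
16 | malonic acid | OC(=O)CC(=O)O | starting material
17 | 3-{[(5S,9S,10S)-labda-7,13E-dien-15-yl]oxy}-3-oxopropanoic acid | CC1=CC[C@H]2C(C)(C)CCC[C@]2(C)[C@H]1CC/C(C)=C/COC(=O)CC(=O)O | intermediate (not isolated)
18 | bis[(5S,9S,10S)-labda-7,13E-dien-15-yl] malonate | CC1=CC[C@H]2C(C)(C)CCC[C@]2(C)[C@H]1CC/C(C)=C/COC(=O)CC(=O)OC/C=C(\C)CC[C@H]1C(C)=CC[C@H]2C(C)(C)CCC[C@]12C | target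

**Totals.** Total step count: 8. Longest linear sequence: 7 steps (step 1 or step 2, then steps 3–8).

**Steps most likely to fail**

Step 6 (key step). The triflate may ionise without the concerted shift of C4: ion-pair return or E2 loss of triflic acid, γ-silyl-assisted 1,3-elimination to a cyclopropane, or migration of C1 or of the methyl group. Ring A would then not form cleanly, or the C5 configuration would not be relayed. In the fallback, ring A is still made by a five-to-six ring expansion, but through a hydroxyl-driven semipinacol shift, and ring B is closed afterwards from a tertiary carbinol. It sets out from enal 6 and comes back at 14. Addition of 1-ethoxyvinyllithium to 2,2-dimethylcyclopentanone with acidic work-up should give 1-(1-hydroxy-2,2-dimethylcyclopentyl)ethan-1-one F1. Its dianion (LDA, 2 equiv) is condensed with 6 and the aldol dehydrated (p-TsOH) to the hydroxy dienone F2. The conjugate silyl transfer of step 4 should convert this into the (R)-β-silyl hydroxy ketone F3, and the reduction of step 5 should give the (S)-secondary, tertiary diol F4. Mesylation of the secondary hydroxyl alone (MsCl, Et3N, 0 °C) gives the monomesylate F5. Et3Al (CH2Cl2, −78 °C) forms the aluminium alkoxide, whose C4–C10 bond migrates to C5 anti to the mesylate with inversion. This stereospecific semipinacol ring expansion should give the 2-substituted 3,3-dimethylcyclohexanone F6. MeCeCl2 (THF, −78 °C) adds to the ketone in the presence of the acetate to give the tertiary alcohol F7. SnCl4 (CH2Cl2, −78 °C) ionises it to the same C10 cation, which closes ring B onto the allylsilane to give 14.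

Step 1. C-methylation of the hindered tetrasubstituted enolate 2 next to a quaternary carbon may be slower than proton transfer. That would return the unmethylated ketone or place the methyl group on the acetyl carbon. The fallback builds the quaternary methyl group by cyclopropanation instead of alkylation; it sets out from 1 and comes back at 3. Conjugate addition to 1 with Me2CuLi in the presence of Me3SiCl should give the silyl enol ether {[1-(2,2-dimethylcyclopentylidene)ethyl]oxy}trimethylsilane F8. Simmons–Smith cyclopropanation (Et2Zn, CH2I2) of this electron-rich alkene gives the siloxycyclopropane trimethyl[(1,4,4-trimethylspiro[2.4]heptan-1-yl)oxy]silane F9. NaOH in MeOH desilylates it and opens the cyclopropanolate at the bond to the CH2 group, which becomes the new methyl group of 3.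

Step 3. Proton transfer from the enal to enolate 7, acyl transfer from the acetate, or retro-aldol cleavage of 8 before elimination may intervene. The fallback is a Wittig olefination in place of the aldol condensation; it sets out from 3 and comes back at 10. Br2 in MeOH brominates the only enolisable position of 3 to give 2-bromo-1-(1,2,2-trimethylcyclopentyl)ethan-1-one F10. PPh3 in toluene gives [2-oxo-2-(1,2,2-trimethylcyclopentyl)ethyl]triphenylphosphonium bromide F11. Aqueous NaOH gives the stabilised ylide 1-(1,2,2-trimethylcyclopentyl)-2-(triphenyl-λ5-phosphanylidene)ethan-1-one F12. Heating F12 with enal 6 in toluene should give the E-dienone 10.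

Further compounds
F1 | step 6 | 1-(1-hydroxy-2,2-dimethylcyclopentyl)ethan-1-one | CC(=O)C1(O)CCCC1(C)C
F2 | step 6 | (2E,6E,8E)-10-(1-hydroxy-2,2-dimethylcyclopentyl)-3,7-dimethyl-10-oxodeca-2,6,8-trien-1-yl acetate | CC(=O)OC/C=C(C)/CC/C=C(C)/C=C/C(=O)C1(O)CCCC1(C)C
F3 | step 6 | (2E,6E,8R)-8-[dimethyl(phenyl)silyl]-10-(1-hydroxy-2,2-dimethylcyclopentyl)-3,7-dimethyl-10-oxodeca-2,6-dien-1-yl acetate | CC1(C)CCCC1(O)C(=O)C[C@@H]([Si](C)(C)c1ccccc1)/C(C)=C/CC/C(C)=C/COC(C)=O
F4 | step 6 | (2E,6E,8R,10S)-8-[dimethyl(phenyl)silyl]-10-hydroxy-10-(1-hydroxy-2,2-dimethylcyclopentyl)-3,7-dimethyldeca-2,6-dien-1-yl acetate | CC1(C)CCCC1(O)[C@@H](O)C[C@@H]([Si](C)(C)c1ccccc1)/C(C)=C/CC/C(C)=C/COC(C)=O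
F5 | step 6 | (2E,6E,8R,10S)-8-[dimethyl(phenyl)silyl]-10-(1-hydroxy-2,2-dimethylcyclopentyl)-10-[(methanesulfonyl)oxy]-3,7-dimethyldeca-2,6-dien-1-yl acetate | CC1(C)CCCC1(O)[C@@H](OS(C)(=O)=O)C[C@@H]([Si](C)(C)c1ccccc1)/C(C)=C/CC/C(C)=C/COC(C)=O
F6 | step 6 | (2E,6E,8R)-8-[dimethyl(phenyl)silyl]-9-[(1S)-2,2-dimethyl-6-oxocyclohexyl]-3,7-dimethylnona-2,6-dien-1-yl acetate | O=C1CCCC(C)(C)[C@@H]1C[C@@H]([Si](C)(C)c1ccccc1)/C(C)=C/CC/C(C)=C/COC(C)=O
F7 | step 6 | (2E,6E,8R)-8-[dimethyl(phenyl)silyl]-9-[(1S)-2-hydroxy-2,6,6-trimethylcyclohexyl]-3,7-dimethylnona-2,6-dien-1-yl acetate | CC1(O)CCCC(C)(C)[C@@H]1C[C@@H]([Si](C)(C)c1ccccc1)/C(C)=C/CC/C(C)=C/COC(C)=O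
F8 | step 1 | {[1-(2,2-dimethylcyclopentylidene)ethyl]oxy}trimethylsilane | CC(O[Si](C)(C)C)=C1CCCC1(C)C
F9 | step 1 | trimethyl[(1,4,4-trimethylspiro[2.4]heptan-1-yl)oxy]silane | CC1(O[Si](C)(C)C)CC12CCCC2(C)C
F10 | step 3 | 2-bromo-1-(1,2,2-trimethylcyclopentyl)ethan-1-one | BrCC(=O)C1(C)CCCC1(C)C
F11 | step 3 | [2-oxo-2-(1,2,2-trimethylcyclopentyl)ethyl]triphenylphosphonium bromide | [Br-].O=C(C[P+](c1ccccc1)(c1ccccc1)c1ccccc1)C1(C)CCCC1(C)C
F12 | step 3 | 1-(1,2,2-trimethylcyclopentyl)-2-(triphenyl-λ5-phosphanylidene)ethan-1-one | O=C(C=P(c1ccccc1)(c1ccccc1)c1ccccc1)C1(C)CCCC1(C)C
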